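**Retrosynthetic overview**

1. Cadiolide A (11) ⇐ tri-O-methyl ether 10, by cleavage of the three aryl methyl ethers.
2. 10 ⇐ alkenyl bromide 9 + arylboronic acid 3 + CO, by a three-component carbonylative Suzuki–Miyaura coupling at C3 that makes the C3–C(=O) bond and then, last, the C(=O)–aryl bond.
3. Enabling feature: the ketone carbon is a one-carbon bridge between C3 of the butenolide ring (an sp2 carbon alpha to the lactone C2=O that can carry bromine) and a 3,5-dibromo-4-oxyphenyl ring identical with the ring on C4. CO can therefore supply the bridge and one boron reagent both aryl rings.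
4. 9 ⇐ dibromide 8 + 3 (C4-selective Suzuki–Miyaura coupling); 8 ⇐ 3,4-dibromofuran-2(5H)-one + 4-methoxybenzaldehyde (vinylogous aldol condensation, sets the Z alkene); 3 ⇐ 2,6-dibromoanisole (C–H borylation para to OMe).
5. Rings: none is built; the butenolide ring and the three benzene rings are bought and only joined.

Key step: step 4

Remark: 3,4-dibromofuran-2(5H)-one (4) is taken as a purchasable compound; in the Z alkene the aryl group and the ring oxygen lie on the same side.

**Route**

Step 1
Reactants: 1 2,6-dibromoanisole
Product: 3 (3,5-dibromo-4-methoxyphenyl)boronic acid, via pinacol boronate 2 (not isolated)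
Conditions: [Ir(OMe)(cod)]2 (1 mol%), dtbpy (2 mol%), B2pin2 (0.55 equiv), THF, 80 °C; then NaIO4 (3 equiv), aq HCl (cat.), THF/H2O, rt
Reagents that add atoms: bis(pinacolato)diboron CC1(C)OB(OC1(C)C)B1OC(C)(C)C(C)(C)O1; water O
Why: Iridium-catalysed aromatic C–H borylation is sterically controlled and the only C–H bond of 1 without an ortho substituent is the one para to OMe, the aryl bromides are left alone by the iridium boryl catalyst, and periodate cleavage of the pinacol unit then frees the boronic acid (C–H borylation followed by oxidative boronate hydrolysis).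

Step 2
Reactants: 4 3,4-dibromofuran-2(5H)-one; 5 4-methoxybenzaldehyde
Product: 8 (Z)-3,4-dibromo-5-(4-methoxybenzylidene)furan-2(5H)-one, via silyloxyfuran 6 (not isolated), via silyl aldol adduct 7 (not isolated)
Conditions: TBSOTf (1.2 equiv), i-Pr2NEt (3 equiv), CH2Cl2, 0 °C to rt; then DBU (2 equiv), rt to 40 °C
Reagents that add atoms: none
Why: Soft enolisation gives 2-silyloxyfuran 6, which adds through C5 to the silyl-activated aldehyde (vinylogous Mukaiyama aldol reaction), and DBU then effects E1cB loss of silanolate from both diastereomers of 7 to the thermodynamically preferred Z alkene, in which the aryl group lies on the side of the ring oxygen and away from the C4 bromine.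

Step 3
Reactants: 8 (Z)-3,4-dibromo-5-(4-methoxybenzylidene)furan-2(5H)-one; 3 (3,5-dibromo-4-methoxyphenyl)boronic acid
Product: 9 (Z)-3-bromo-4-(3,5-dibromo-4-methoxyphenyl)-5-(4-methoxybenzylidene)furan-2(5H)-one
Conditions: PdCl2(MeCN)2 (5 mol%), AsPh3 (20 mol%), Ag2O (3 equiv), 3 (1.05 equiv), THF, argon, 65 °C
Reagents that add atoms: none
Why: Zerovalent palladium adds preferentially to the C4–Br bond of 8 (the beta carbon of the enoate, the more electrophilic site), and Ag2O-promoted transfer of the aryl group of 3 followed by reductive elimination gives 9, while the more hindered C3–Br bond and the aryl bromides flanking OMe are kept for the next step (site-selective Suzuki–Miyaura coupling as known for 3,4-dibromobutenolides, with a limiting charge of the boronic acid).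

Step 4
Reactants: 9 (Z)-3-bromo-4-(3,5-dibromo-4-methoxyphenyl)-5-(4-methoxybenzylidene)furan-2(5H)-one; 3 (3,5-dibromo-4-methoxyphenyl)boronic acid
Product: 10 (Z)-3-(3,5-dibromo-4-methoxybenzoyl)-4-(3,5-dibromo-4-methoxyphenyl)-5-(4-methoxybenzylidene)furan-2(5H)-one
Conditions: PdCl2(PPh3)2 (5 mol%), K2CO3 (3 equiv), 3 (1.5 equiv), CO (5 bar), anisole, 80 °C
Reagents that add atoms: carbon monoxide [C-]#[O+]
Why: Zerovalent palladium adds oxidatively to the C3–Br bond of 9, CO inserts into the C3–Pd bond to give an acylpalladium complex, the aryl group of 3 is transferred from boron, and reductive elimination from the acyl(aryl)palladium complex forms the bond between the ketone carbon and the dibromoanisyl ring last. The closest known reaction type is the three-component carbonylative Suzuki–Miyaura coupling of alkenyl and aryl halides with arylboronic acids. No ring is closed and no stereocentre is formed; the Z alkene takes no part and is the thermodynamic isomer. The step needs ketone formation to outrun direct aryl coupling at C3, which CO pressure and the hindered, slowly transmetalating C3–palladium centre (flanked by C2=O and the C4 aryl ring) should secure. It also needs the alkenyl C–Br bond to react ahead of the aryl C–Br bonds, which the electron-poor alpha-bromoenoate, set against electron-rich aryl bromides ortho to OMe, the weakly donating PPh3 ligand and CO-saturated palladium should secure. The alkylidene group is already in place, so no acidic C5–H is left to give a dienolate that could trap the acylpalladium intermediate.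

Step 5
Reactants: 10 (Z)-3-(3,5-dibromo-4-methoxybenzoyl)-4-(3,5-dibromo-4-methoxyphenyl)-5-(4-methoxybenzylidene)furan-2(5H)-one
Product: 11 cadiolide A
Conditions: BBr3 (9 equiv), CH2Cl2, −78 °C to rt; then H2O
Reagents that add atoms: none
Why: BBr3 cleaves aryl methyl ethers by Lewis acid complexation and bromide attack at methyl (the two 2,6-dibromoanisole ethers, twisted out of conjugation, should be especially labile), while the lactone, the ketone, the aryl bromides and the thermodynamically preferred Z alkene are expected to survive.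

**Compound list**

1 | 2,6-dibromoanisole (1,3-dibromo-2-methoxybenzene) | COc1c(Br)cccc1Br | starting material
2 | 2-(3,5-dibromo-4-methoxyphenyl)-4,4,5,5-tetramethyl-1,3,2-dioxaborolane | COc1c(Br)cc(cc1Br)B1OC(C)(C)C(C)(C)O1 | intermediate
3 | (3,5-dibromo-4-methoxyphenyl)boronic acid | COc1c(Br)cc(cc1Br)B(O)O | intermediate
4 | 3,4-dibromofuran-2(5H)-one | O=C1OCC(Br)=C1Br | starting material
5 | 4-methoxybenzaldehyde | COc1ccc(C=O)cc1 | starting material
6 | tert-butyl[(3,4-dibromofuran-2-yl)oxy]dimethylsilane | CC(C)(C)[Si](C)(C)Oc1occ(Br)c1Br | intermediate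
7 | 3,4-dibromo-5-[(tert-butyldimethylsilyloxy)(4-methoxyphenyl)methyl]furan-2(5H)-one, racemic, both diastereomers at C5 and the carbinol carbon (both stereocentres are lost in the elimination) | COc1ccc(cc1)C(O[Si](C)(C)C(C)(C)C)C1OC(=O)C(Br)=C1Br | intermediate
8 | (Z)-3,4-dibromo-5-(4-methoxybenzylidene)furan-2(5H)-one | O=C1O/C(=C\c2ccc(OC)cc2)C(Br)=C1Br | intermediate
9 | (Z)-3-bromo-4-(3,5-dibromo-4-methoxyphenyl)-5-(4-methoxybenzylidene)furan-2(5H)-one | O=C1O/C(=C\c2ccc(OC)cc2)C(c2cc(Br)c(OC)c(Br)c2)=C1Br | intermediate
10 | (Z)-3-(3,5-dibromo-4-methoxybenzoyl)-4-(3,5-dibromo-4-methoxyphenyl)-5-(4-methoxybenzylidene)furan-2(5H)-one (tri-O-methylcadiolide A) | O=C1O/C(=C\c2ccc(OC)cc2)C(c2cc(Br)c(OC)c(Br)c2)=C1C(=O)c1cc(Br)c(OC)c(Br)c1 | intermediate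
11 | cadiolide A, (Z)-3-(3,5-dibromo-4-hydroxybenzoyl)-4-(3,5-dibromo-4-hydroxyphenyl)-5-(4-hydroxybenzylidene)furan-2(5H)-one | O=C1O/C(=C\c2ccc(O)cc2)C(c2cc(Br)c(O)c(Br)c2)=C1C(=O)c1cc(Br)c(O)c(Br)c1 | target

**Count and risks**

Total steps: 5. Longest linear sequence: 4 steps (step 2, step 3, step 4, step 5; equally step 1, step 3, step 4, step 5).

Steps most likely to fail:

Step 4. Two processes may go wrong. Transfer of the aryl group from boron may overtake CO insertion at the hindered C3–palladium centre, which gives direct arylation at C3. Oxidative addition into the aryl C–Br bonds may lead to chain growth. The fallback sets out from 9. A Nozaki–Hiyama–Kishi coupling of 9 with purchased 3,5-dibromo-4-methoxybenzaldehyde (CrCl2, NiCl2 cat., DMF, rt to 50 °C) goes through an alkenylchromium reagent and needs no CO, and the electron-poor alkenyl bromide should be activated ahead of the aryl bromides. It should give the racemic secondary alcohol (Z)-4-(3,5-dibromo-4-methoxyphenyl)-3-[(3,5-dibromo-4-methoxyphenyl)(hydroxy)methyl]-5-(4-methoxybenzylidene)furan-2(5H)-one F1. Oxidation with Dess–Martin periodinane (CH2Cl2, rt) comes back to the route at 10.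

Step 2. Addition–elimination of DBU or of the dienolate at C4, the beta carbon that carries a leaving group, may cost the C4 bromine, and the elimination may stay incomplete. The fallback sets out from 4 and puts the C4 aryl group on first. Suzuki–Miyaura coupling of 4 with 3 (PdCl2(MeCN)2, AsPh3, Ag2O, THF, 65 °C) should give 3-bromo-4-(3,5-dibromo-4-methoxyphenyl)furan-2(5H)-one F2, which has no leaving group at the beta carbon. The same TBSOTf/i-Pr2NEt/DBU sequence with 5 should then proceed by way of tert-butyl{[3-bromo-4-(3,5-dibromo-4-methoxyphenyl)furan-2-yl]oxy}dimethylsilane F3 and 3-bromo-5-[(tert-butyldimethylsilyloxy)(4-methoxyphenyl)methyl]-4-(3,5-dibromo-4-methoxyphenyl)furan-2(5H)-one F4. It comes back to the route at 9, which enters step 4.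

Step 1. Conversion in the C–H borylation may be poor, through catalyst loss by insertion of iridium into the C–Br bonds or through the hindered, electron-rich arene. The fallback sets out from 1. Electrophilic iodination para to OMe (NIS, TfOH cat., MeCN, rt) should give 1,3-dibromo-5-iodo-2-methoxybenzene F5. Iodine–magnesium exchange (i-PrMgCl·LiCl, THF, −40 °C), which leaves the two C–Br bonds alone, should give (3,5-dibromo-4-methoxyphenyl)magnesium chloride F6. Trapping with 2-isopropoxy-4,4,5,5-tetramethyl-1,3,2-dioxaborolane comes back to the route at 2, which is hydrolysed to 3 as in step 1.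

**Further compounds**

F1 | step 4 | (Z)-4-(3,5-dibromo-4-methoxyphenyl)-3-[(3,5-dibromo-4-methoxyphenyl)(hydroxy)methyl]-5-(4-methoxybenzylidene)furan-2(5H)-one, racemic | O=C1O/C(=C\c2ccc(OC)cc2)C(c2cc(Br)c(OC)c(Br)c2)=C1C(O)c1cc(Br)c(OC)c(Br)c1
F2 | step 2 | 3-bromo-4-(3,5-dibromo-4-methoxyphenyl)furan-2(5H)-one | O=C1OCC(c2cc(Br)c(OC)c(Br)c2)=C1Br
F3 | step 2 | tert-butyl{[3-bromo-4-(3,5-dibromo-4-methoxyphenyl)furan-2-yl]oxy}dimethylsilane | CC(C)(C)[Si](C)(C)Oc1occ(-c2cc(Br)c(OC)c(Br)c2)c1Br
F4 | step 2 | 3-bromo-5-[(tert-butyldimethylsilyloxy)(4-methoxyphenyl)methyl]-4-(3,5-dibromo-4-methoxyphenyl)furan-2(5H)-one, racemic, both diastereomers | COc1ccc(cc1)C(O[Si](C)(C)C(C)(C)C)C1OC(=O)C(Br)=C1c1cc(Br)c(OC)c(Br)c1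
F5 | step 1 | 1,3-dibromo-5-iodo-2-methoxybenzene | COc1c(Br)cc(I)cc1Br
F6 | step 1 | (3,5-dibromo-4-methoxyphenyl)magnesium chloride | COc1c(Br)cc([Mg]Cl)cc1Br
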